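Readings and results were computed with constants of no real substance; noise was put on by code.

Slowness is the question here: has the starting material in this flask had time to go?

- north-west: starting material 1.5 M (in portions, 3); reagent 1.8 M; protic impurity 0.075 M; initiator 11 mM; the very flask that is asked about, followed so far; portions every 40 s
- flask: starting material 1.5 M (in portions, 3); reagent 1.80 M; protic impurity 0.0750 M; initiator 11 mM; time 15 min; the portions of starting material follow each other after 40 s, the first at the start

- north-west (time / min: starting material / %, product / %): 0.500: 30.4, 0.3; 0.833: 62.0, 4.1; 1.33: 53.0, 7.3; 2.00: 77.5, 16.2; 4.00: 57.9, 37.0; 6.00: 43.0, 53.6

(readings scatter by 1 percentage point)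

- the state of affairs at 15 min: stopped, and by what, or still going (forward and back rates have come level / the reagent has run out first / all of the starting material has reacted / it is still moving)
- conversion of starting material at 15 min
- amount of product at 15 min, in percent of the starting material charged
- amount of product if the flask were left three thousand times as long, in percent of the starting material charged

- the numbers in the tables scatter with a standard deviation of 1 percentage point
- the reaction counts as stopped when no species that holds the starting material changes by six tenths of a point or more over the second half of the time

The north-west run is this flask followed so far. With all portions in, the starting material falls by a factor 1.34 from 2.00 min to 4.00 min and 1.35 from there to 6.00 min. These are equal within the scatter, so we read a first-order decay with constant 0.147 min⁻¹. We carry its half-life, the time in which the starting material present halves: 4.71 min.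

What would have to be true for this flask to have stopped by 15 min? Its starting material would have to stand still over the second half of the time. Reagent running out is one way to that, but at an assumed one to one, 1.80 M of reagent stands above 1.5 M of starting material, so we take starting material as the limiting reagent. Otherwise the decay would have to be over by 7.50 min. Our reckoning from the last reading gives 34.5% then and 11.4% at 15 min, a drop of 23 percentage points, well outside the stopping margin, so we say it is still moving. The balance at 4.00 min and 6.00 min falls short by 4.25% on average, and we book that as lost.

The forecast says it is still moving, with conversion 87%, product 85% and 98% in the long run, reading the gap as “a short-lived intermediate, not a dead loss”, and its long-run figure stands above our 95.8%.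

| Asked | Our reckoning | Flask |
|---|---|---|
| conversion | 88.6% | 88.5% |
| product | 84.3% | 83.5% |
| product, long left | 95.8% | 95.0% |

The state of the flask at 15 min: it is still moving.

    2 first chain carrier → ended chains A (k = 4.50 × 10⁶ M⁻¹ s⁻¹)
    starting material + initiating radical → capped initiator + first chain carrier (k = 1.16 × 10⁷ M⁻¹ s⁻¹)
    initiator → 2 initiating radical (k = 5.10 × 10⁻⁵ s⁻¹)
    starting material + second chain carrier → by-product + first chain carrier (k = 82800 M⁻¹ s⁻¹)
    reagent + first chain carrier → product + second chain carrier (k = 1.07 × 10⁵ M⁻¹ s⁻¹)
    starting material + protic impurity → quenched substrate (k = 0.0318 M⁻¹ s⁻¹)
    2 second chain carrier → ended chains B (k = 6.20 × 10⁸ M⁻¹ s⁻¹)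

In the flask the starting material goes from 34.5% at 7.50 min to 11.5% at 15.0 min, a stretch of 1.59 of our half-lives of 4.71 min, with 30% of the reagent still there. Its step with the second chain carrier gives it a half-life of 4.7 min at 15.0 min, much shorter than the 250 h at 4.58 min of its step with the protic impurity, and quenched substrate stands at 5.00%.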